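All runs stem from a simulated flask from invented constants, noise included.

In a closed, stirred vessel at constant temperature, starting material meets coupling partner and a small charge of free catalyst. We want the part of the starting material reacted by 12 min in two new flasks, grey and red; starting material parked in the idle adduct counts as reacted.

| flask | starting material | coupling partner | free catalyst | remark | time |
|---|---|---|---|---|---|
| south | 0.050 M | 2.4 equiv | 1 mol% | run made earlier |  |
| north | 0.050 M | 2.1 equiv | 1 mol% | run made earlier |  |
| north-east | 0.050 M | 2.8 equiv | 1 mol% | run made earlier |  |
| grey | 0.050 M | 2.60 equiv | 1 mol% |  | 12 min |
| red | 0.050 M | 2.00 equiv | 1 mol% |  | 12 min |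

| run | time / min | starting material / % | product / % |
|---|---|---|---|
| south | 0.667 | 87.9 | 5.1 |
| south | 1.33 | 76.8 | 10.4 |
| south | 2.50 | 62.3 | 18.0 |
| south | 4.00 | 50.7 | 26.2 |
| south | 8.00 | 35.0 | 34.2 |
| north | 1.50 | 77.3 | 11.3 |
| north | 3.00 | 62.3 | 20.2 |
| north | 5.00 | 49.6 | 24.7 |
| north | 6.00 | 46.6 | 27.8 |
| north | 8.00 | 38.8 | 31.4 |
| north-east | 0.667 | 85.4 | 7.1 |
| north-east | 1.33 | 76.8 | 13.3 |
| north-east | 2.50 | 62.4 | 19.1 |
| north-east | 4.00 | 48.4 | 27.2 |
| north-east | 8.00 | 28.4 | 38.1 |

(each reading ± 1 percentage point)

- part of the starting material that has reacted at the end, grey
- part of the starting material that has reacted at the end, red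
- what raising the equivalents of coupling partner from its lowest to its highest value here does to the part of the starting material that has reacted (changes below 5 percentage points count as none) (no change / it falls / it rises)

- for by-product the idle adduct is counted in
- steps under discussion: catalyst intermediate A -> catalyst intermediate B; coupling partner + free catalyst -> catalyst intermediate A; catalyst intermediate D -> free catalyst + product; starting material + by-product <-> idle adduct; free catalyst -> spent catalyst; starting material + catalyst intermediate C -> catalyst intermediate D; catalyst intermediate B -> by-product + catalyst intermediate C
- what has gone from starting material into another species counts as reacted, even if it can come back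

The south run slows well before its starting material is consumed. It loses 0.181 /min of the charge up to 0.667 min, but 0.0392 /min between 4.00 min and 8.00 min. The ratio of those two rates, 4.62, is larger than the ratio of the two starting-material readings, 2.51, so we read the excess as working catalyst dying.

The midpoints of those two intervals lie 5.67 min apart. This gives, as a reading, a fade time, the time in which the rate of loss halves (an apparent deactivation half-life), of 2.57 min. The north-east run gives 2.66 min.

A rate that keeps halving adds up to a finite tail: the present rate times 3.70 min, the fade time over the logarithm of two. At 8.00 min we reckon the rate of the south run at 0.0229 /min, so we estimate the tail at 8.5 percentage points, of which 5.6 points arrives by 12 min.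

Grey's 2.60 equiv lies midway between the south and north-east runs, which puts it at 68.3% at 8.00 min. Red, carried below the north run along the slope of the runs, stands at 59.7%. Our own reckoning is therefore 73.9% for grey and 65.3% for red, a rise.

The forecast says 78% for grey and 67% for red, and on the trend: it rises. It parts from us on the last stretch: “Adding about 10 and 8 points over the last 4 min gives about 78% and 67%.”

The flasks give 76.0% for grey and 61.7% for red; on the trend, it rises, by 14 points.

    catalyst intermediate A → catalyst intermediate B (k = 24.0 /min)
    coupling partner + free catalyst → catalyst intermediate A (k = 260 /M/min)
    catalyst intermediate D → free catalyst + product (k = 47.0 /min)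
    starting material + by-product ⇌ idle adduct, settled at all times (K = 530 /M)
    free catalyst → spent catalyst (k = 0.710 /min)
    starting material + catalyst intermediate C → catalyst intermediate D (k = 6500 /M/min)
    catalyst intermediate B → by-product + catalyst intermediate C (k = 1200 /min)

With the step from free catalyst to spent catalyst struck out, the difference between grey and red shrinks from 14 points to 0.27 points, which makes that step the largest single effect on the gap. Our tail, estimated from the south run, puts 2.9 points after 12 min. Left until 120 min, grey gains 4.1 points and reaches 80.1%, while red gains 2.1 points and reaches 63.8%.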